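## Retrosynthetic overview

1. The CH2NMe2 side chain is added last by a Mannich reaction at the free indole C3′ of the hexacyclic amine.
2. The hexacycle comes from an achiral 2‑(5‑hydroxy‑7‑methoxyindol‑4‑yl)‑N‑methyltryptamine and formaldehyde. A chiral phosphoric acid catalyses a dearomative Pictet–Spengler/oxa‑cyclisation cascade that forms C1–C9a and C4a–O, the piperidine and dihydrofuran rings, and both stereocentres in one step.
3. The 2‑aryltryptamine comes from a Suzuki coupling (indole C2 to indole C4′) of a 2‑borylated tryptamine methyl carbamate with 5‑benzyloxy‑4‑bromo‑7‑methoxyindole. The carbamate then becomes N‑CH3 with LiAlH4 and the benzyl group is removed with H2.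
4. The bromoindole comes from a Bartoli synthesis on a nitroarene made from 3‑methoxy‑4‑nitrophenol; the boronate comes from tryptamine.
5. Ring order: pyrrole ring of the oxygenated indole, then the biaryl bond, then piperidine and dihydrofuran together (the indoline arises by dearomatisation).

Assumption: the sense of induction of the new step cannot be predicted with certainty; the enantiomer of TRIP used is the one that gives the (4aS,9aR) product. Locants 4a/9a follow β‑carboline numbering; primed locants refer to the methoxyindole.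

## Route

Step 1
Reactants: 1 tryptamine
Product: 2 methyl N‑[2‑(1H‑indol‑3‑yl)ethyl]carbamate
Conditions: ClCO2Me (1.05 equiv), NaHCO3, EtOAc–H2O, 0 °C → rt
Reagents that add atoms: methyl chloroformate, COC(=O)Cl
Why: Schotten–Baumann N‑acylation of the primary amine, which is far more nucleophilic than the indole N–H; the carbamate masks nitrogen for steps 2 and 6 and supplies the future N‑methyl carbon.

Step 2
Reactants: 2 methyl N‑[2‑(1H‑indol‑3‑yl)ethyl]carbamate
Product: 3 methyl N‑{2‑[2‑(4,4,5,5‑tetramethyl‑1,3,2‑dioxaborolan‑2‑yl)‑1H‑indol‑3‑yl]ethyl}carbamate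
Conditions: [Ir(cod)OMe]2 (1.5 mol %), dtbpy (3 mol %), B2pin2 (1.0 equiv), THF, 60 °C
Reagents that add atoms: bis(pinacolato)diboron, CC1(C)OB(OC1(C)C)B1OC(C)(C)C(C)(C)O1
Why: Iridium‑catalysed C–H borylation of a 3‑substituted N–H indole goes to C2, the C–H next to nitrogen, and one equivalent of diboron stops it at the mono‑boronate; the carbamate N–H is tolerated.

Step 3
Reactants: 4 3‑methoxy‑4‑nitrophenol
Product: 5 2‑bromo‑5‑methoxy‑4‑nitrophenol
Conditions: NBS (1.0 equiv), DMF, 0 °C → rt
Reagents that add atoms: N‑bromosuccinimide, O=C1CCC(=O)N1Br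
Why: Electrophilic aromatic bromination ortho to the phenol at the open site para to OMe; the other ortho site is flanked by OH and OMe and the para site carries NO2.

Step 4
Reactants: 5 2‑bromo‑5‑methoxy‑4‑nitrophenol
Product: 6 1‑(benzyloxy)‑2‑bromo‑5‑methoxy‑4‑nitrobenzene
Conditions: BnBr, K2CO3, DMF, rt
Reagents that add atoms: benzyl bromide, BrCc1ccccc1
Why: Williamson etherification of the acidic nitrophenol; the benzyl ether withstands the Grignard reagent of step 5 and LiAlH4 in step 7.

Step 5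
Reactants: 6 1‑(benzyloxy)‑2‑bromo‑5‑methoxy‑4‑nitrobenzene
Product: 8 5‑(benzyloxy)‑4‑bromo‑7‑methoxy‑1H‑indole, via nitrosoarene 7 (not isolated)
Conditions: CH2=CHMgBr (3.3 equiv), THF, −45 °C; aq. NH4Cl
Reagents that add atoms: vinylmagnesium bromide, C=C[Mg]Br
Why: Bartoli indole synthesis, for which the ortho‑OMe group is the required ortho substituent; O‑attack gives nitrosoarene 7, a second vinyl Grignard adds, and the [3,3]‑shift goes to the only free ortho carbon, so Br ends at C4 and OBn at C5.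

Step 6
Reactants: 3 methyl N‑{2‑[2‑(pinacolboryl)‑1H‑indol‑3‑yl]ethyl}carbamate; 8 5‑(benzyloxy)‑4‑bromo‑7‑methoxy‑1H‑indole
Product: 9 methyl N‑{2‑[2‑(5‑benzyloxy‑7‑methoxy‑1H‑indol‑4‑yl)‑1H‑indol‑3‑yl]ethyl}carbamate
Conditions: SPhos Pd G3 (3 mol %), K3PO4, dioxane–H2O (5:1), 80 °C
Reagents that add atoms: none
Why: Suzuki–Miyaura coupling; a fast‑activating SPhos palladacycle should couple the hindered, electron‑rich bromide before the 2‑indolyl boronate protodeboronates, and the free N–H groups and the carbamate are inert.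

Step 7
Reactants: 9 methyl N‑{2‑[2‑(5‑benzyloxy‑7‑methoxy‑1H‑indol‑4‑yl)‑1H‑indol‑3‑yl]ethyl}carbamate
Product: 11 2‑[2‑(5‑benzyloxy‑7‑methoxy‑1H‑indol‑4‑yl)‑1H‑indol‑3‑yl]‑N‑methylethanamine, via formamide 10 (not isolated)
Conditions: LiAlH4 (4 equiv), THF, reflux; NaOH/H2O work‑up
Reagents that add atoms: none
Why: LiAlH4 reduces the methyl carbamate through formamide 10 to the N‑methyl amine; the benzyl ether, the biaryl and both indoles are not touched.

Step 8
Reactants: 11 2‑[2‑(5‑benzyloxy‑7‑methoxy‑1H‑indol‑4‑yl)‑1H‑indol‑3‑yl]‑N‑methylethanamine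
Product: 12 7‑methoxy‑4‑{3‑[2‑(methylamino)ethyl]‑1H‑indol‑2‑yl}‑1H‑indol‑5‑ol
Conditions: H2 (1 atm), 10% Pd/C, EtOH–EtOAc, rt; used crude under Ar
Reagents that add atoms: none
Why: Hydrogenolysis of the benzyl ether at 1 atm frees the phenol that serves as the internal nucleophile in step 9; the indoles and the amine are not reduced under these conditions.

Step 9
Reactants: 12 7‑methoxy‑4‑{3‑[2‑(methylamino)ethyl]‑1H‑indol‑2‑yl}‑1H‑indol‑5‑ol
Product: 15 (4aS,9aR)‑hexacyclic benzofuro[3,2‑b]indoline amine (the target lacking CH2NMe2), via iminium ion 13 (not isolated), via spiroindolenine 14 (not isolated)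
Conditions: (CH2O)n (1.05 equiv), TRIP [3,3′‑bis(2,4,6‑triisopropylphenyl)‑BINOL hydrogen phosphate] (10 mol %; the enantiomer that delivers (4aS,9aR)‑15), 4 Å MS, toluene–CHCl3 (3:1), 0.02 M, 25 → 50 °C, Ar
Reagents that add atoms: formaldehyde (charged as paraformaldehyde), C=O
Why: Proposed new method: the secondary amine takes up the single equivalent of formaldehyde (so the free C3′ is not hydroxymethylated) and is ionised to iminium 13 as a contact ion pair with the chiral phosphate, which is held by hydrogen bonds to the phenol O–H and the indole N–H; reversible C3 attack gives spiroindolenine 14, and the enantiodetermining event is the suprafacial transfer of the aminomethyl carbon from C3 to C2 (retro‑Mannich/Mannich) with capture of the emerging C3 benzylic cation by the phenol oxygen, so the anion fixes C9a and the cis 5/5 fusion then dictates C4a; the closest known reactions are the racemic acid‑promoted Pictet–Spengler/oxa‑cyclisation cascade of 2‑(2‑hydroxyaryl)tryptamines and chiral phosphoric acid‑catalysed Pictet–Spengler reactions of N‑alkyltryptamines, neither of which sets a dearomatised C4a/C9a pair enantioselectively.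

Step 10
Reactants: 15 (4aS,9aR)‑hexacyclic benzofuro[3,2‑b]indoline amine
Product: 16 the target, (4aS,9aR)‑configured, with 3′‑CH2NMe2
Conditions: Me2N+=CH2 I− (1.3 equiv), MeCN–AcOH (10:1), rt; aq. NaOH
Reagents that add atoms: Eschenmoser's salt (N,N‑dimethylmethyleneiminium iodide), C=[N+](C)C.[I-]
Why: Mannich reaction (gramine synthesis) with a preformed iminium salt; indole C3′ is the most nucleophilic carbon in 15, aminomethylation of the indoline N–H is reversible and lost on basic work‑up, and the two quaternary centres cannot epimerise.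

## Compound list

1 | tryptamine | NCCc1c[nH]c2ccccc12 | starting material
2 | methyl N‑[2‑(1H‑indol‑3‑yl)ethyl]carbamate | COC(=O)NCCc1c[nH]c2ccccc12 | intermediate
3 | methyl N‑{2‑[2‑(4,4,5,5‑tetramethyl‑1,3,2‑dioxaborolan‑2‑yl)‑1H‑indol‑3‑yl]ethyl}carbamate | COC(=O)NCCc1c(B2OC(C)(C)C(C)(C)O2)[nH]c2ccccc12 | intermediate
4 | 3‑methoxy‑4‑nitrophenol | COc1cc(O)ccc1[N+](=O)[O-] | starting material
5 | 2‑bromo‑5‑methoxy‑4‑nitrophenol | COc1cc(O)c(Br)cc1[N+](=O)[O-] | intermediate
6 | 1‑(benzyloxy)‑2‑bromo‑5‑methoxy‑4‑nitrobenzene | COc1cc(OCc2ccccc2)c(Br)cc1[N+](=O)[O-] | intermediate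
7 | 1‑(benzyloxy)‑2‑bromo‑5‑methoxy‑4‑nitrosobenzene (not isolated) | COc1cc(OCc2ccccc2)c(Br)cc1N=O | intermediate
8 | 5‑(benzyloxy)‑4‑bromo‑7‑methoxy‑1H‑indole | COc1cc(OCc2ccccc2)c(Br)c2cc[nH]c12 | intermediate
9 | methyl N‑{2‑[2‑(5‑benzyloxy‑7‑methoxy‑1H‑indol‑4‑yl)‑1H‑indol‑3‑yl]ethyl}carbamate | COC(=O)NCCc1c(-c2c(OCc3ccccc3)cc(OC)c3[nH]ccc23)[nH]c2ccccc12 | intermediate
10 | N‑{2‑[2‑(5‑benzyloxy‑7‑methoxy‑1H‑indol‑4‑yl)‑1H‑indol‑3‑yl]ethyl}formamide (not isolated) | O=CNCCc1c(-c2c(OCc3ccccc3)cc(OC)c3[nH]ccc23)[nH]c2ccccc12 | intermediate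
11 | 2‑[2‑(5‑benzyloxy‑7‑methoxy‑1H‑indol‑4‑yl)‑1H‑indol‑3‑yl]‑N‑methylethanamine | CNCCc1c(-c2c(OCc3ccccc3)cc(OC)c3[nH]ccc23)[nH]c2ccccc12 | intermediate
12 | 7‑methoxy‑4‑{3‑[2‑(methylamino)ethyl]‑1H‑indol‑2‑yl}‑1H‑indol‑5‑ol | CNCCc1c(-c2c(O)cc(OC)c3[nH]ccc23)[nH]c2ccccc12 | intermediate
13 | N‑methyl‑N‑methylidene‑2‑[2‑(5‑hydroxy‑7‑methoxy‑1H‑indol‑4‑yl)‑1H‑indol‑3‑yl]ethanaminium, chiral phosphate counter‑ion (not isolated) | C=[N+](C)CCc1c(-c2c(O)cc(OC)c3[nH]ccc23)[nH]c2ccccc12 | intermediate
14 | 7‑methoxy‑4‑(1′‑methylspiro[indole‑3,3′‑pyrrolidin]‑2‑yl)‑1H‑indol‑5‑ol (not isolated; spiro centre not defined, forms reversibly) | CN1CCC2(C1)C(-c1c(O)cc(OC)c3[nH]ccc13)=Nc1ccccc12 | intermediate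
15 | (4aS,9aR)‑hexacycle: 2‑methyl‑tetrahydro‑β‑carboline whose C9a is bonded to C4′ and whose C4a is bonded through oxygen to C5′ of 7‑methoxy‑1H‑indole (cis‑fused benzofuro[3,2‑b]indoline, N9–H free) | COc1cc2c(c3cc[nH]c13)[C@@]13CN(C)CC[C@]1(O2)c1ccccc1N3 | intermediate
16 | (4aS,9aR)‑hexacycle 15 carrying CH2NMe2 at C3′ of the methoxyindole (CNP0318114.2) | COc1cc2c(c3c(CN(C)C)c[nH]c13)[C@@]13CN(C)CC[C@]1(O2)c1ccccc1N3 | target

## Step count and risks

Total steps: 10. Longest linear sequence: 8 steps (4 → 16, steps 3–10); the tryptamine branch is 7 steps (1 → 16).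

**Step 9 (proposed new cascade).** The enantioselectivity is unproven: a racemic background reaction through phenol‑assisted ionisation of the hemiaminal, slow rotation about the biaryl axis, or reversibility could erode it. Fallback: setting out from 12, the known acid‑promoted racemic cascade is run (37% aq. CH2O, 1.05 equiv, AcOH, 50 °C), through the same 13 and 14. It gives 15 together with an equal amount of its mirror image ent‑15 F1. Preparative chiral‑phase SFC separates the two, and the route is rejoined at 15.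

**Step 6 (Suzuki coupling).** The 2‑indolyl boronate 3 may protodeboronate faster than it couples with the hindered, electron‑rich bromide 8. Fallback: setting out from 8, the indole C2–aryl bond is made by building the tryptamine indole instead. Copper‑free Sonogashira coupling of 8 with tert‑butyl but‑3‑yn‑1‑ylcarbamate (XPhos Pd G3, Cs2CO3, MeCN, 80 °C) gives the aryl alkyne, tert‑butyl N‑{4‑[5‑(benzyloxy)‑7‑methoxy‑1H‑indol‑4‑yl]but‑3‑yn‑1‑yl}carbamate F2. Larock heteroannulation with 2‑iodoaniline (Pd(OAc)2, K2CO3, LiCl, DMF, 100 °C) puts the bulky aryl group at C2 and the aminoethyl chain at C3, giving the Boc analogue of 9, tert‑butyl N‑{2‑[2‑(5‑benzyloxy‑7‑methoxy‑1H‑indol‑4‑yl)‑1H‑indol‑3‑yl]ethyl}carbamate F3. LiAlH4 in refluxing THF reduces the Boc group to N‑methyl through the same formamide 10, and the route is rejoined at 11.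

**Step 10 (Mannich reaction).** C3′ is peri to the fully substituted C9a, and the indoline ring and the C6′ position are competing nucleophilic sites. Fallback: setting out from 15, C3′ is formylated at the iminium oxidation level with the smaller, more electrophilic Vilsmeier reagent ((chloromethylene)dimethyliminium chloride, CH2Cl2–DMF, 0 °C). This gives the C3′‑(dimethyliminio)methyl chloride of 15 F4, which deactivates the ring against a second attack. It is reduced in the same flask with NaBH4 in MeOH; any N‑aminomethyl group on the indoline falls off on aqueous work‑up. The route comes back at 16.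

## Further compounds

F1 | step 9 | ent‑15, the (4aR,9aS) enantiomer of 15 | COc1cc2c(c3cc[nH]c13)[C@]13CN(C)CC[C@@]1(O2)c1ccccc1N3
F2 | step 6 | tert‑butyl N‑{4‑[5‑(benzyloxy)‑7‑methoxy‑1H‑indol‑4‑yl]but‑3‑yn‑1‑yl}carbamate | CC(C)(C)OC(=O)NCCC#Cc1c(OCc2ccccc2)cc(OC)c2[nH]ccc12
F3 | step 6 | tert‑butyl N‑{2‑[2‑(5‑benzyloxy‑7‑methoxy‑1H‑indol‑4‑yl)‑1H‑indol‑3‑yl]ethyl}carbamate | CC(C)(C)OC(=O)NCCc1c(-c2c(OCc3ccccc3)cc(OC)c3[nH]ccc23)[nH]c2ccccc12
F4 | step 10 | C3′‑(dimethyliminio)methyl chloride of 15 | COc1cc2c(c3c(C=[N+](C)C)c[nH]c13)[C@@]13CN(C)CC[C@]1(O2)c1ccccc1N3.[Cl-]
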